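**Retrosynthetic overview** (carotenoid numbering; the chain runs C7…C15, C15'…C7')
1. The target is the mono-3-sulfate of C2-symmetric (2R,3R,2'R,3'R)-nostoxanthin, so the last events are global desilylation and O-sulfation of one of the two homotopic 3-hydroxyls.
2. Key disconnection: the C12'–C13' single bond inside the diene C11'=C12'–C13'(CH3)=C14'. The chain is taken up to the alkyne oxidation level, giving a C16 terminal trienyne and a C24 methyl-capped hexaenyne, which a titanium-mediated reductive alkyne–alkyne cross-coupling joins in one operation (C12'–C13' bond, the 11'E and 13'E double bonds, the complete eleven-double-bond chromophore).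
3. Enabling feature: the inner carbons of that diene carry only H (C12') and CH3 (C13'), while the outer carbons C11' and C14' carry the conjugated arms, which is the substitution pattern of a head-to-head metallacyclopentadiene of two alkenyl-alkynes. The two trimethylcyclohexene end rings are identical, so both alkynes come from one C15 aldehyde.
4. C15 aldehyde: Stille coupling of a ring enol triflate with a stannyl dienol, then oxidation. C16 alkyne: one-carbon Colvin homologation. C24 alkyne: two Horner–Wadsworth–Emmons extensions (C5 ester phosphonate, then a C4 propargylic phosphonate).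
5. Rings: no carbocycle is formed. Both six-membered rings come from ketoisophorone (C2 oxygen by Rubottom hydroxylation and lipase resolution, C3 by hydroxyl-directed reduction). The only rings made are the transient titanacyclopropene and then titanacyclopentadiene of the key step.

Key step: step 15

Assumption: the lipase in step 2 is taken to follow the usual size rule for secondary alcohols, with the C(CH3)2 side as the large group, so the (5S)-ketol is acetylated and the wanted (5R)-ketol stays free.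

**Step 1**
Reactants: 1 ketoisophorone (2,6,6-trimethylcyclohex-2-ene-1,4-dione)
Product: 4 rac-5-hydroxy-2,6,6-trimethylcyclohex-2-ene-1,4-dione, via trimethylsilyl dienol ether 2 (not isolated), via 5-trimethylsilyloxy enedione 3 (not isolated)
Conditions: LiN(SiMe3)2, Me3SiCl, THF, −78 °C; then mCPBA, CH2Cl2, 0 °C; then 1 M HCl, THF, 0 °C
Reagents that add atoms: mCPBA, OOC(=O)c1cccc(Cl)c1
Why: Rubottom oxidation; only C5 can be deprotonated kinetically (the C1 carbonyl has no α-hydrogen) and the electron-rich silyl enol ether double bond is epoxidised in preference to the enone double bond, the new stereocentre being formed racemic.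

**Step 2**
Reactants: 4 rac-5-hydroxy-2,6,6-trimethylcyclohex-2-ene-1,4-dione
Product: 5 (5R)-5-hydroxy-2,6,6-trimethylcyclohex-2-ene-1,4-dione
Conditions: lipase from Burkholderia cepacia (Amano PS), vinyl acetate, t-BuOMe, 30 °C, run slightly past half conversion; chromatography
Reagents that add atoms: none
Why: Lipase-catalysed kinetic resolution by enantioselective transesterification of an α'-hydroxy enone, which should acetylate the (5S)-enantiomer and leave the (5R)-alcohol that becomes C2 of the rings.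

**Step 3**
Reactants: 5 (5R)-5-hydroxy-2,6,6-trimethylcyclohex-2-ene-1,4-dione
Product: 6 (4R,5R)-4,5-dihydroxy-2,6,6-trimethylcyclohex-2-en-1-one (trans-diol)
Conditions: Me4NBH(OAc)3, MeCN/AcOH (1:1), −30 °C
Reagents that add atoms: none
Why: Hydroxyl-directed (Saksena–Evans) reduction: the acetoxyborohydride bound to the 5-OH delivers hydride to the adjacent C4 carbonyl on the face syn to that oxygen, which sets 4R with the trans-diol; the hindered C1 carbonyl, flanked by the quaternary carbon and lacking an α-oxygen, should be left.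

**Step 4**
Reactants: 6 (4R,5R)-4,5-dihydroxy-2,6,6-trimethylcyclohex-2-en-1-one
Product: 7 (4R,5R)-4,5-bis(tert-butyldimethylsilyloxy)-2,6,6-trimethylcyclohex-2-en-1-one
Conditions: t-BuMe2SiOTf, 2,6-lutidine, CH2Cl2, 0 °C → rt
Reagents that add atoms: tert-butyldimethylsilyl triflate, CC(C)(C)[Si](C)(C)OS(=O)(=O)C(F)(F)F
Why: Silyl triflate silylation, reactive enough for the neopentyl 5-OH, gives base- and organometallic-stable ethers without touching the stereocentres.

**Step 5**
Reactants: 7 (4R,5R)-4,5-bis(tert-butyldimethylsilyloxy)-2,6,6-trimethylcyclohex-2-en-1-one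
Product: 9 (4R,5R)-4,5-bis(tert-butyldimethylsilyloxy)-2,6,6-trimethylcyclohex-1-en-1-yl trifluoromethanesulfonate, via lithium enolate 8 (not isolated)
Conditions: LiBH(sec-Bu)3, THF, −78 °C; then PhNTf2, −78 → 0 °C
Reagents that add atoms: N-phenylbis(trifluoromethanesulfonimide), O=S(=O)(N(c1ccccc1)S(=O)(=O)C(F)(F)F)C(F)(F)F
Why: Conjugate reduction with enolate O-triflation (as practised on carvone-type 2-methylcyclohexenones); 1,2-attack is blocked by the flanking quaternary carbon, and the enolate formed regiospecifically gives the tetrasubstituted enol triflate.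

**Step 6**
Reactants: 10 (E)-3-methylpent-2-en-4-yn-1-ol
Product: 11 (2E,4E)-3-methyl-5-(tributylstannyl)penta-2,4-dien-1-ol
Conditions: Bu3SnH, PdCl2(PPh3)2 (cat.), THF, 0 °C → rt
Reagents that add atoms: tributyltin hydride, CCCC[SnH](CCCC)CCCC
Why: Palladium-catalysed syn-hydrostannation of the terminal alkyne places tin on the terminal carbon and gives the (E)-vinylstannane.

**Step 7**
Reactants: 9 (4R,5R)-4,5-bis(tert-butyldimethylsilyloxy)-2,6,6-trimethylcyclohex-1-en-1-yl trifluoromethanesulfonate; 11 (2E,4E)-3-methyl-5-(tributylstannyl)penta-2,4-dien-1-ol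
Product: 12 (2E,4E)-5-[(4R,5R)-4,5-bis(tert-butyldimethylsilyloxy)-2,6,6-trimethylcyclohex-1-en-1-yl]-3-methylpenta-2,4-dien-1-ol
Conditions: Pd2(dba)3 (cat.), AsPh3, LiCl, NMP, 60 °C
Reagents that add atoms: none
Why: Stille coupling under the AsPh3/LiCl/NMP conditions used for hindered 2,6,6-trimethylcyclohexenyl triflates forms C6–C7 with retention of the stannane geometry.

**Step 8**
Reactants: 12 (2E,4E)-5-[(4R,5R)-4,5-bis(tert-butyldimethylsilyloxy)-2,6,6-trimethylcyclohex-1-en-1-yl]-3-methylpenta-2,4-dien-1-ol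
Product: 13 (2E,4E)-5-[(4R,5R)-4,5-bis(tert-butyldimethylsilyloxy)-2,6,6-trimethylcyclohex-1-en-1-yl]-3-methylpenta-2,4-dienal (C15 aldehyde)
Conditions: MnO2, CH2Cl2, rt, dark
Reagents that add atoms: none
Why: Chemoselective MnO2 oxidation of the allylic alcohol to the dienal.

**Step 9**
Reactants: 13 C15 aldehyde
Product: 14 (4R,5R)-4,5-bis(tert-butyldimethylsilyloxy)-1-[(1E,3E)-3-methylhexa-1,3-dien-5-yn-1-yl]-2,6,6-trimethylcyclohex-1-ene (C16 trienyne)
Conditions: Me3SiCHN2, LiN(i-Pr)2, THF, −78 → 0 °C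
Reagents that add atoms: trimethylsilyldiazomethane, C[Si](C)(C)C=[N+]=[N-]
Why: Colvin rearrangement (addition of lithiated trimethylsilyldiazomethane, Peterson-type elimination, loss of N2 and 1,2-hydrogen shift of the alkylidene carbene), a one-carbon homologation that works on enals without base-sensitive intermediates.

**Step 10**
Reactants: 13 C15 aldehyde; 15 triethyl (E)-3-methyl-4-phosphonobut-2-enoate (commercial E/Z mixture, E drawn)
Product: 16 ethyl (2E,4E,6E,8E)-9-[(4R,5R)-4,5-bis(tert-butyldimethylsilyloxy)-2,6,6-trimethylcyclohex-1-en-1-yl]-3,7-dimethylnona-2,4,6,8-tetraenoate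
Conditions: LiN(SiMe3)2, THF/DMPU, −78 → 0 °C; chromatography to remove the minor 2Z isomer
Reagents that add atoms: none
Why: Horner–Wadsworth–Emmons olefination with the stabilised C5 phosphonate, the standard retinoate chain extension, should give mainly the all-E ester.

**Step 11**
Reactants: 16 ethyl tetraenoate
Product: 17 (2E,4E,6E,8E)-9-[(4R,5R)-4,5-bis(tert-butyldimethylsilyloxy)-2,6,6-trimethylcyclohex-1-en-1-yl]-3,7-dimethylnona-2,4,6,8-tetraen-1-ol
Conditions: i-Bu2AlH, CH2Cl2, −78 °C; Rochelle salt work-up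
Reagents that add atoms: none
Why: i-Bu2AlH reduces the conjugated ester 1,2 to the allylic alcohol without affecting silyl ethers or the polyene.

**Step 12**
Reactants: 17 tetraenol
Product: 18 (2E,4E,6E,8E)-9-[(4R,5R)-4,5-bis(tert-butyldimethylsilyloxy)-2,6,6-trimethylcyclohex-1-en-1-yl]-3,7-dimethylnona-2,4,6,8-tetraenal (C20 aldehyde)
Conditions: MnO2, CH2Cl2, rt, dark
Reagents that add atoms: none
Why: MnO2 oxidation of the allylic alcohol to the retinal-type aldehyde.

**Step 13**
Reactants: 19 1-bromobut-2-yne; 20 triethyl phosphite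
Product: 21 diethyl but-2-yn-1-ylphosphonate
Conditions: neat, 130 °C, EtBr distilled off
Reagents that add atoms: none
Why: Michaelis–Arbuzov reaction of the primary propargylic bromide.

**Step 14**
Reactants: 18 C20 aldehyde; 21 diethyl but-2-yn-1-ylphosphonate
Product: 22 (4R,5R)-4,5-bis(tert-butyldimethylsilyloxy)-1-[(1E,3E,5E,7E,9E)-3,7-dimethyltrideca-1,3,5,7,9-pentaen-11-yn-1-yl]-2,6,6-trimethylcyclohex-1-ene (C24 hexaenyne)
Conditions: LiN(SiMe3)2, THF, −78 → 0 °C, dark
Reagents that add atoms: none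
Why: Horner–Wadsworth–Emmons olefination with a propargylic phosphonate, an established E-selective route to conjugated enynes, forms C15=C15' and installs the methyl-capped triple bond.

**Step 15**
Reactants: 22 C24 hexaenyne; 14 C16 trienyne
Product: 25 2,3,2',3'-tetrakis-O-(tert-butyldimethylsilyl)-(2R,3R,2'R,3'R)-nostoxanthin, via titanacyclopropene 23 (not isolated), via titanacyclopentadiene 24 (not isolated)
Conditions: 22 (1.1 equiv), Ti(OiPr)4 (1.1 equiv), i-PrMgCl (2.2 equiv), Et2O/toluene, −78 → −45 °C; then 14 (1.0 equiv), −45 → −25 °C; then H2O, → rt; argon, dark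
Reagents that add atoms: none
Why: Proposed new method: Ti(OiPr)4 and two equivalents of i-PrMgCl give (η2-propene)Ti(OiPr)2, a divalent titanium equivalent, which exchanges propene for the internal triple bond of 22 to give titanacyclopropene 23; the terminal triple bond of 14 then inserts into the less hindered Ti–C(CH3) bond to close titanacyclopentadiene 24 (oxidative cyclisation of two alkynes at titanium, forming C12'–C13'), and water cleaves both Ti–C(sp2) bonds with retention. The closest known reaction type is the titanium alkoxide-mediated reductive cross-coupling of a preformed internal-alkyne complex with a second alkyne to give stereodefined 1,3-dienes; it has not been shown for two undirected, polyene-conjugated alkynes, hence the label. The only ring closed is the transient five-membered metallacycle, and it fixes the geometry: inside it titanium is cis to C12' across C13'=C14' and cis to C13' across C11'=C12', so stereoretentive protonolysis leaves both new double bonds E. No stereocentre is formed, and the four silyloxy-bearing centres are remote and inert. The step needs head-to-head regiochemistry and cross- rather than homo-coupling: the first rests on the substitution pattern of the diene (conjugating alkenyl arms prefer the positions next to titanium, the small H and CH3 the inner positions where the C–C bond forms), the second on completing the formation of 23, with 22 in slight excess so that no free low-valent titanium remains, before 14 is added. Chemoselectivity for the triple bonds over the polyene rests on the stronger binding of alkynes to the low-valent titanium alkoxide at −45 °C.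

**Step 16**
Reactants: 25 tetrakis-silyl nostoxanthin
Product: 26 (2R,3R,2'R,3'R)-nostoxanthin (β,β-carotene-2,3,2',3'-tetrol)
Conditions: Bu4NF, THF, rt → 40 °C, dark
Reagents that add atoms: none
Why: Fluoride-mediated desilylation removes all four silyl ethers under basic conditions that the polyene tolerates.

**Step 17**
Reactants: 26 (2R,3R,2'R,3'R)-nostoxanthin
Product: 27 (2R,3R,2'R,3'R)-nostoxanthin 3-(hydrogen sulfate) (CNP0229621.3)
Conditions: SO3·pyridine (≤1 equiv), pyridine, 0 °C → rt, dark; chromatography with recovery of unreacted 26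
Reagents that add atoms: sulfur trioxide–pyridine complex, O=S(=O)([O-])[n+]1ccccc1
Why: O-sulfation with SO3·pyridine; the two 3-hydroxyls of C2-symmetric 26 are homotopic, so sulfation of either gives 27, the neopentyl 2-hydroxyls next to the gem-dimethyl carbon should react much more slowly, and limiting reagent should hold back the bis-sulfate.

**Compound list**
1 | ketoisophorone (2,6,6-trimethylcyclohex-2-ene-1,4-dione) | CC1=CC(=O)CC(C)(C)C1=O | starting material
2 | 2,6,6-trimethyl-4-(trimethylsilyloxy)cyclohexa-2,4-dien-1-one | CC1=CC(O[Si](C)(C)C)=CC(C)(C)C1=O | intermediate (not isolated)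
3 | rac-2,6,6-trimethyl-5-(trimethylsilyloxy)cyclohex-2-ene-1,4-dione | CC1=CC(=O)C(O[Si](C)(C)C)C(C)(C)C1=O | intermediate (not isolated)
4 | rac-5-hydroxy-2,6,6-trimethylcyclohex-2-ene-1,4-dione | CC1=CC(=O)C(O)C(C)(C)C1=O | intermediate
5 | (5R)-5-hydroxy-2,6,6-trimethylcyclohex-2-ene-1,4-dione | CC1=CC(=O)[C@H](O)C(C)(C)C1=O | intermediate
6 | (4R,5R)-4,5-dihydroxy-2,6,6-trimethylcyclohex-2-en-1-one (trans) | CC1=C[C@@H](O)[C@H](O)C(C)(C)C1=O | intermediate
7 | (4R,5R)-4,5-bis(tert-butyldimethylsilyloxy)-2,6,6-trimethylcyclohex-2-en-1-one | CC1=C[C@@H](O[Si](C)(C)C(C)(C)C)[C@H](O[Si](C)(C)C(C)(C)C)C(C)(C)C1=O | intermediate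
8 | lithium (4R,5R)-4,5-bis(tert-butyldimethylsilyloxy)-2,6,6-trimethylcyclohex-1-en-1-olate | CC1=C(O[Li])C(C)(C)[C@@H](O[Si](C)(C)C(C)(C)C)[C@H](O[Si](C)(C)C(C)(C)C)C1 | intermediate (not isolated)
9 | (4R,5R)-4,5-bis(tert-butyldimethylsilyloxy)-2,6,6-trimethylcyclohex-1-en-1-yl trifluoromethanesulfonate | CC1=C(OS(=O)(=O)C(F)(F)F)C(C)(C)[C@@H](O[Si](C)(C)C(C)(C)C)[C@H](O[Si](C)(C)C(C)(C)C)C1 | intermediate
10 | (E)-3-methylpent-2-en-4-yn-1-ol | C#C/C(C)=C/CO | starting material
11 | (2E,4E)-3-methyl-5-(tributylstannyl)penta-2,4-dien-1-ol | CCCC[Sn](CCCC)(CCCC)/C=C/C(C)=C/CO | intermediate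
12 | C15 alcohol: (2E,4E)-5-[(4R,5R)-4,5-bis(tert-butyldimethylsilyloxy)-2,6,6-trimethylcyclohex-1-en-1-yl]-3-methylpenta-2,4-dien-1-ol | CC1=C(/C=C/C(C)=C/CO)C(C)(C)[C@@H](O[Si](C)(C)C(C)(C)C)[C@H](O[Si](C)(C)C(C)(C)C)C1 | intermediate
13 | C15 aldehyde: (2E,4E)-5-[same ring]-3-methylpenta-2,4-dienal | CC1=C(/C=C/C(C)=C/C=O)C(C)(C)[C@@H](O[Si](C)(C)C(C)(C)C)[C@H](O[Si](C)(C)C(C)(C)C)C1 | intermediate
14 | C16 trienyne: (4R,5R)-4,5-bis(tert-butyldimethylsilyloxy)-1-[(1E,3E)-3-methylhexa-1,3-dien-5-yn-1-yl]-2,6,6-trimethylcyclohex-1-ene | CC1=C(/C=C/C(C)=C/C#C)C(C)(C)[C@@H](O[Si](C)(C)C(C)(C)C)[C@H](O[Si](C)(C)C(C)(C)C)C1 | intermediate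
15 | triethyl (E)-3-methyl-4-phosphonobut-2-enoate | CCOC(=O)/C=C(/CP(=O)(OCC)OCC)C | starting material
16 | C20 ester: ethyl (2E,4E,6E,8E)-9-[same ring]-3,7-dimethylnona-2,4,6,8-tetraenoate | CC1=C(/C=C/C(C)=C/C=C/C(C)=C/C(=O)OCC)C(C)(C)[C@@H](O[Si](C)(C)C(C)(C)C)[C@H](O[Si](C)(C)C(C)(C)C)C1 | intermediate
17 | C20 alcohol: (2E,4E,6E,8E)-9-[same ring]-3,7-dimethylnona-2,4,6,8-tetraen-1-ol | CC1=C(/C=C/C(C)=C/C=C/C(C)=C/CO)C(C)(C)[C@@H](O[Si](C)(C)C(C)(C)C)[C@H](O[Si](C)(C)C(C)(C)C)C1 | intermediate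
18 | C20 aldehyde: (2E,4E,6E,8E)-9-[same ring]-3,7-dimethylnona-2,4,6,8-tetraenal | CC1=C(/C=C/C(C)=C/C=C/C(C)=C/C=O)C(C)(C)[C@@H](O[Si](C)(C)C(C)(C)C)[C@H](O[Si](C)(C)C(C)(C)C)C1 | intermediate
19 | 1-bromobut-2-yne | CC#CCBr | starting material
20 | triethyl phosphite | CCOP(OCC)OCC | starting material
21 | diethyl but-2-yn-1-ylphosphonate | CC#CCP(=O)(OCC)OCC | intermediate
22 | C24 hexaenyne: (4R,5R)-4,5-bis(tert-butyldimethylsilyloxy)-1-[(1E,3E,5E,7E,9E)-3,7-dimethyltrideca-1,3,5,7,9-pentaen-11-yn-1-yl]-2,6,6-trimethylcyclohex-1-ene | CC1=C(/C=C/C(C)=C/C=C/C(C)=C/C=C/C#CC)C(C)(C)[C@@H](O[Si](C)(C)C(C)(C)C)[C@H](O[Si](C)(C)C(C)(C)C)C1 | intermediate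
23 | titanacyclopropene of 22: Ti(OiPr)2 bridging C13' and C14' | CC1=C(/C=C/C(C)=C/C=C/C(C)=C/C=C/C2=C(C)[Ti]2(OC(C)C)OC(C)C)C(C)(C)[C@@H](O[Si](C)(C)C(C)(C)C)[C@H](O[Si](C)(C)C(C)(C)C)C1 | intermediate (not isolated)
24 | diisopropoxytitanacyclopentadiene: Ti bonded to C14' (C24 arm) and C11' (C16 arm), ring carbons C13' (CH3) and C12' (H) joined by the new bond | CC1=C(/C=C/C(C)=C/C=C/C(C)=C/C=C/C2=C(C)C=C(/C=C(C)/C=C/C3=C(C)C[C@@H](O[Si](C)(C)C(C)(C)C)[C@H](O[Si](C)(C)C(C)(C)C)C3(C)C)[Ti]2(OC(C)C)OC(C)C)C(C)(C)[C@@H](O[Si](C)(C)C(C)(C)C)[C@H](O[Si](C)(C)C(C)(C)C)C1 | intermediate (not isolated)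
25 | 2,3,2',3'-tetrakis-O-(tert-butyldimethylsilyl)-(2R,3R,2'R,3'R)-nostoxanthin (all-E) | CC1=C(/C=C/C(C)=C/C=C/C(C)=C/C=C/C=C(C)/C=C/C=C(C)/C=C/C2=C(C)C[C@@H](O[Si](C)(C)C(C)(C)C)[C@H](O[Si](C)(C)C(C)(C)C)C2(C)C)C(C)(C)[C@@H](O[Si](C)(C)C(C)(C)C)[C@H](O[Si](C)(C)C(C)(C)C)C1 | intermediate
26 | (2R,3R,2'R,3'R)-nostoxanthin (all-E) | CC1=C(/C=C/C(C)=C/C=C/C(C)=C/C=C/C=C(C)/C=C/C=C(C)/C=C/C2=C(C)C[C@@H](O)[C@H](O)C2(C)C)C(C)(C)[C@@H](O)[C@H](O)C1 | intermediate
27 | (2R,3R,2'R,3'R)-nostoxanthin 3-(hydrogen sulfate), CNP0229621.3 | CC1=C(/C=C/C(C)=C/C=C/C(C)=C/C=C/C=C(C)/C=C/C=C(C)/C=C/C2=C(C)C[C@@H](OS(=O)(=O)O)[C@H](O)C2(C)C)C(C)(C)[C@@H](O)[C@H](O)C1 | target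

**Totals**
Total step count: 17.
Longest linear sequence: 14 steps (1, 2, 3, 4, 5, 7, 8, 10, 11, 12, 14, 15, 16, 17).

**Steps most likely to fail**

Step 15 (Proposed new method). The insertion may go through the wrong regioisomeric metallacycle, each alkyne may homo-couple, or the low-valent titanium may bind or reduce the polyene instead of the triple bonds. The fallback uses known chemistry and sets out from 22 and 14. Hydrozirconation of 22 with excess Cp2Zr(H)Cl (THF, 40 °C, so that zirconium settles on the methyl-bearing carbon) followed by I2 should give the (13'E)-alkenyl iodide F1. Hydrostannation of 14 (Bu3SnH, PdCl2(PPh3)2) should give the (E)-trienylstannane F2. Stille coupling of F1 with F2 (Pd2(dba)3, AsPh3, NMP, 25–40 °C) comes back to the route at 25.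

Step 17. Sulfation may run on to the second, equivalent ring, and the hindered 2-hydroxyl may compete, so that mono-selectivity is lost. The fallback differentiates one 3-oxygen before the halves are joined and sets out from 14. HF·pyridine in pyridine/THF at 0 °C should remove the less hindered 3-O-silyl group to give the mono-ol alkyne F3, and Et3SiCl/imidazole then gives the 3-O-triethylsilyl ether F4. Coupling of F4 with 22 as in step 15 gives the mixed silyl ether F5. Pyridinium p-toluenesulfonate in MeOH/CH2Cl2 at 0 °C removes only the triethylsilyl group to give the mono-ol F6. SO3·pyridine sulfates this single free hydroxyl to give the tris-silyl sulfate F7, and Bu4NF comes back to the route at 27.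

Step 2. The lipase may discriminate poorly between the enantiomers of a carbinol flanked by a quaternary carbon, or slow acylation may leave the alcohol with too little enrichment. The fallback moves the resolution to the diol stage and sets out from 4. Me4NBH(OAc)3 reduction of racemic 4 should give the racemic trans-diol F8. Lipase/vinyl acetate acylation of its unhindered 4-hydroxyl (trans-cycloalkane-1,2-diols are good lipase substrates) should give the (4R,5R)-4-acetate F9 as the fast-reacting enantiomer, separated from the unreacted (4S,5S)-diol. K2CO3/MeOH comes back to the route at 6.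

Further compounds
F1 | step 15 | (13'E)-alkenyl iodide of 22: (4R,5R)-4,5-bis(tert-butyldimethylsilyloxy)-1-[(1E,3E,5E,7E,9E,11E)-12-iodo-3,7-dimethyltrideca-1,3,5,7,9,11-hexaen-1-yl]-2,6,6-trimethylcyclohex-1-ene | CC1=C(/C=C/C(C)=C/C=C/C(C)=C/C=C/C=C(C)/I)C(C)(C)[C@@H](O[Si](C)(C)C(C)(C)C)[C@H](O[Si](C)(C)C(C)(C)C)C1
F2 | step 15 | (E)-trienylstannane of 14: tributyl[(1E,3E,5E)-6-[(4R,5R)-4,5-bis(tert-butyldimethylsilyloxy)-2,6,6-trimethylcyclohex-1-en-1-yl]-4-methylhexa-1,3,5-trien-1-yl]stannane | CC1=C(/C=C/C(C)=C/C=C/[Sn](CCCC)(CCCC)CCCC)C(C)(C)[C@@H](O[Si](C)(C)C(C)(C)C)[C@H](O[Si](C)(C)C(C)(C)C)C1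
F3 | step 17 | C16 trienyne with free 3-OH and 2-O-tert-butyldimethylsilyl (2R,3R) | CC1=C(/C=C/C(C)=C/C#C)C(C)(C)[C@@H](O[Si](C)(C)C(C)(C)C)[C@H](O)C1
F4 | step 17 | C16 trienyne with 3-O-triethylsilyl and 2-O-tert-butyldimethylsilyl (2R,3R) | CC1=C(/C=C/C(C)=C/C#C)C(C)(C)[C@@H](O[Si](C)(C)C(C)(C)C)[C@H](O[Si](CC)(CC)CC)C1
F5 | step 17 | 2,3,2'-tris-O-(tert-butyldimethylsilyl)-3'-O-(triethylsilyl)nostoxanthin | CC1=C(/C=C/C(C)=C/C=C/C(C)=C/C=C/C=C(C)/C=C/C=C(C)/C=C/C2=C(C)C[C@@H](O[Si](CC)(CC)CC)[C@H](O[Si](C)(C)C(C)(C)C)C2(C)C)C(C)(C)[C@@H](O[Si](C)(C)C(C)(C)C)[C@H](O[Si](C)(C)C(C)(C)C)C1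
F6 | step 17 | 2,3,2'-tris-O-(tert-butyldimethylsilyl)nostoxanthin (free 3'-OH) | CC1=C(/C=C/C(C)=C/C=C/C(C)=C/C=C/C=C(C)/C=C/C=C(C)/C=C/C2=C(C)C[C@@H](O)[C@H](O[Si](C)(C)C(C)(C)C)C2(C)C)C(C)(C)[C@@H](O[Si](C)(C)C(C)(C)C)[C@H](O[Si](C)(C)C(C)(C)C)C1
F7 | step 17 | 2,3,2'-tris-O-(tert-butyldimethylsilyl)nostoxanthin 3'-(hydrogen sulfate) | CC1=C(/C=C/C(C)=C/C=C/C(C)=C/C=C/C=C(C)/C=C/C=C(C)/C=C/C2=C(C)C[C@@H](OS(=O)(=O)O)[C@H](O[Si](C)(C)C(C)(C)C)C2(C)C)C(C)(C)[C@@H](O[Si](C)(C)C(C)(C)C)[C@H](O[Si](C)(C)C(C)(C)C)C1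
F8 | step 2 | rac-trans-4,5-dihydroxy-2,6,6-trimethylcyclohex-2-en-1-one (racemate, one enantiomer drawn) | CC1=C[C@@H](O)[C@H](O)C(C)(C)C1=O
F9 | step 2 | (4R,5R)-4-acetoxy-5-hydroxy-2,6,6-trimethylcyclohex-2-en-1-one | CC1=C[C@@H](OC(C)=O)[C@H](O)C(C)(C)C1=O
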